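**Plan**

1. Retrosynthesis: cut the C4=C18 methylene (Mannich methylenation) and the C12–C13 bond (B-alkyl Suzuki coupling), then C9–C10 (oxy-Cope), then C7–C8 (alkenylmetal addition to a ketone), and last C2–C7 and C5–C6 (Diels–Alder reaction of an o-quinone monoketal).
2. Forward: 2-methoxy-3-methylphenol is dearomatised and trapped with benzyl vinyl ether to give a bicyclo[2.2.2]octenone that holds all ring A carbons plus C6 and C7. A Z-dienyl group is added at C7, and the anionic oxy-Cope shift closes ring B and releases ring A as a cis-fused cyclohexene.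
3. Then the C7 ketone is reduced and acetylated, the C9 vinyl group is extended to the E-enoate, and ring A goes from the 1-en-3-one through its epoxide and C4 methylenation to the α-methylene diosphenol.
4. Stereochemistry: absolute configuration comes from resolution of the bicyclic alcohol as its camphanate. C5/C10 (cis) and C9 come from the bicycle and the Z-alkene through a boat transition state, C8 from equilibration, C7 from dissolving-metal reduction, and C13=C14 from an E-enol triflate.
5. Enabling feature: in ring B the quaternary C9 (methyl C20 plus side chain) sits next to the ring-fusion carbon C10, which is allylic to the C1=C2 bond of ring A, and C7 carries oxygen. C7(O)–C8–C9–C10–C1=C2 is therefore the δ,ε-unsaturated carbonyl array that an oxy-Cope shift of the 1,5-diene C9=C8–C7–C2–C1=C10 produces.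

Key step: step 12

Assumption: the cycloadduct is taken as the endo isomer (benzyloxy syn to the new C5=C6 bond), which is immaterial because that carbon becomes a ketone in step 7; racemates 4–7 are drawn as the enantiomer carried on; the epoxide in 29–33 may lie on either face of ring A and is written without configuration because both carbons become trigonal in step 20; clerodane numbering is used for the decalins (ring A = C1–C5, C10; ring B = C5–C10) and β is the face of H10 and the C5 methyl (C19).

**Route**

Step 1
Reactants: 1 2-methoxy-3-methylphenol; 2 benzyl vinyl ether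
Product: 4 rac-7-(benzyloxy)-3,3-dimethoxy-4-methylbicyclo[2.2.2]oct-5-en-2-one (benzyloxy syn to C5=C6), via quinone monoketal 3 (not isolated)
Conditions: PhI(OAc)2, MeOH, 2 (excess), 0 °C → rt
Reagents that add atoms: methanol, CO
Why: Oxidative dearomatisation of the guaiacol in methanol gives the masked o-benzoquinone 3, which is trapped at once in an inverse-electron-demand Diels–Alder reaction in which the nucleophilic CH2 of the enol ether bonds to the methyl-bearing diene terminus (ortho regiochemistry) and the benzyloxy group sits endo, so both bridgeheads and C7 are set relative to each other in racemic form.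

Step 2
Reactants: 4 rac-7-(benzyloxy)-3,3-dimethoxy-4-methylbicyclo[2.2.2]oct-5-en-2-one
Product: 5 rac-7-(benzyloxy)-4-methylbicyclo[2.2.2]oct-5-en-2-one
Conditions: SmI2 (excess), THF/MeOH, rt
Reagents that add atoms: none
Why: Samarium diiodide reduction of an α-alkoxy ketone (ketyl formation, loss of methoxide, protonation of the samarium enolate, run twice) should remove both methoxy groups, while the β-benzyloxy group stays because no enolate can form towards the bridgehead.

Step 3
Reactants: 5 rac-7-(benzyloxy)-4-methylbicyclo[2.2.2]oct-5-en-2-one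
Product: 6 rac-7-(benzyloxy)-4-methylspiro[bicyclo[2.2.2]oct-5-ene-2,2'-[1,3]dioxolane]
Conditions: HOCH2CH2OH, TsOH·H2O (cat.), benzene, reflux, Dean–Stark
Reagents that add atoms: ethylene glycol, OCCO
Why: Acid-catalysed ketalisation with azeotropic removal of water protects the only ketone as its dioxolane.

Step 4
Reactants: 6 rac-7-(benzyloxy)-4-methylspiro[bicyclo[2.2.2]oct-5-ene-2,2'-[1,3]dioxolane]
Product: 7 rac-4-methylspiro[bicyclo[2.2.2]oct-5-ene-2,2'-[1,3]dioxolan]-7-ol (hydroxyl syn to C5=C6)
Conditions: Na, NH3(l), THF, −78 °C; NH4Cl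
Reagents that add atoms: none
Why: Dissolving-metal (Birch-type) cleavage of the benzyl ether leaves the isolated alkene and the ketal untouched, whereas hydrogenolysis would saturate the alkene.

Step 5
Reactants: 7 rac-4-methylspiro[bicyclo[2.2.2]oct-5-ene-2,2'-[1,3]dioxolan]-7-ol
Product: 8 (1S,4R,7S)-4-methylspiro[bicyclo[2.2.2]oct-5-ene-2,2'-[1,3]dioxolan]-7-yl (1S,4R)-camphanate
Conditions: (1S)-camphanic chloride, Et3N, DMAP (cat.), CH2Cl2, 0 °C → rt; separation of the two diastereomers by chromatography or crystallisation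
Reagents that add atoms: (1S)-(−)-camphanic chloride, CC1(C)[C@@]2(C)CC[C@]1(C(=O)Cl)OC2=O
Why: Acylation with an enantiopure acid chloride (classical resolution through diastereomeric esters) should give two separable camphanates, and the one with the (1S,4R) bicycle is kept, its assignment to be secured by X-ray analysis with the camphanoyl unit as internal reference.

Step 6
Reactants: 8 the (1S,4R,7S) camphanate
Product: 9 (1S,4R,7S)-4-methylspiro[bicyclo[2.2.2]oct-5-ene-2,2'-[1,3]dioxolan]-7-ol
Conditions: K2CO3, MeOH, rt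
Reagents that add atoms: none
Why: Base-catalysed transesterification (methanolysis) returns the alcohol as a single enantiomer without touching the ketal or any stereocentre.

Step 7
Reactants: 9 (1S,4R,7S)-4-methylspiro[bicyclo[2.2.2]oct-5-ene-2,2'-[1,3]dioxolan]-7-ol
Product: 10 (1S,4R)-4-methylspiro[bicyclo[2.2.2]oct-5-ene-2,2'-[1,3]dioxolan]-7-one
Conditions: Dess–Martin periodinane, NaHCO3, CH2Cl2, rt
Reagents that add atoms: none
Why: Buffered Dess–Martin oxidation of the secondary alcohol should give the β,γ-unsaturated ketone without double-bond migration, erasing the carbinol centre.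

Step 8
Reactants: 11 but-2-yn-1-ol
Product: 13 (Z)-3-iodo-2-methylbut-2-en-1-ol, via oxamagnesacycle 12 (not isolated)
Conditions: MeMgBr (excess), CuI (cat.), THF, −20 °C → rt; then I2, −78 → 0 °C
Reagents that add atoms: methylmagnesium bromide, C[Mg]Br; iodine, II
Why: Copper-catalysed anti-carbomagnesiation of the propargylic alkoxide delivers methyl to the proximal alkyne carbon and magnesium to the distal one within a five-membered chelate, and iodinolysis with retention places iodine cis to the hydroxymethyl group (Z).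

Step 9
Reactants: 13 (Z)-3-iodo-2-methylbut-2-en-1-ol
Product: 14 (Z)-3-iodo-2-methylbut-2-enal
Conditions: MnO2 (activated), CH2Cl2, rt
Reagents that add atoms: none
Why: Allylic alcohol oxidation with MnO2 is neutral and should not isomerise the tetrasubstituted alkene.

Step 10
Reactants: 14 (Z)-3-iodo-2-methylbut-2-enal
Product: 15 (3Z)-4-iodo-3-methylpenta-1,3-diene (volatile, used as a solution)
Conditions: Ph3PCH3Br, KOtBu, THF, 0 °C; then 14, 0 °C
Reagents that add atoms: methyltriphenylphosphonium bromide, C[P+](c1ccccc1)(c1ccccc1)c1ccccc1.[Br-]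
Why: Wittig methylenation of the aldehyde with the non-stabilised ylide gives the terminal alkene and leaves the Z-configured vinyl iodide unchanged.

Step 11
Reactants: 15 (3Z)-4-iodo-3-methylpenta-1,3-diene; 10 (1S,4R)-4-methylspiro[bicyclo[2.2.2]oct-5-ene-2,2'-[1,3]dioxolan]-7-one
Product: 18 (1S,4R,7R)-4-methyl-7-[(2Z)-3-methylpenta-2,4-dien-2-yl]spiro[bicyclo[2.2.2]oct-5-ene-2,2'-[1,3]dioxolan]-7-ol (dienyl group syn to C5=C6), via dienyllithium 16 (not isolated), via dienylcerium dichloride 17 (not isolated)
Conditions: 15, t-BuLi (2 equiv), Et2O, −78 °C; CeCl3, THF, −78 °C; then 10, −78 → −40 °C; NH4Cl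
Reagents that add atoms: none
Why: Iodine–lithium exchange keeps the alkene geometry, and the organocerium reagent (Imamoto conditions) should add to the enolisable ketone from the face flanked by the etheno bridge, away from the dioxolane-bearing bridge, which sets the carbinol centre with the dienyl group syn to C5=C6 as the sigmatropic shift requires.

Step 12
Reactants: 18 the (1S,4R,7R) dienyl carbinol
Product: 21 (5,10-cis)-3,3-ethylenedioxy-13,14,15,16,18-pentanorcleroda-1,11-dien-7-one (H10, C19 and the C9 vinyl group β; C17 and C20 α), via potassium alkoxide 19 (not isolated), via potassium enolate 20 (not isolated)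
Conditions: KH, 18-crown-6, THF, 0 °C → rt; MeOH, then aq. NH4Cl
Reagents that add atoms: none
Why: Deprotonation gives the crown-ether-separated potassium alkoxide 19, whose oxyanion weakens the C2–C7 bond and triggers an anionic oxy-Cope rearrangement, a suprafacial [3,3]-sigmatropic shift over the 1,5-diene C9=C8–C7–C2–C1=C10 that breaks C2–C7 and forms C9–C10. The closest known reactions are the alkoxide-accelerated oxy-Cope rearrangements of 2-alkenylbicyclo[2.2.2]oct-5-en-2-ols, made from masked o-benzoquinone adducts, to cis-decalins. Ring B (C5–C10) is closed by this concerted sigmatropic bond formation through the only geometry the cage allows, a boat-like transition state, while ring A is released from the bicycle as the C1=C2 cyclohexene. C10 is set because C9 can reach only the face of C10 that carried the C6–C7 bridge, which puts H10 cis to the C5 methyl; C9 is set by the Z geometry of C8=C9, whose inside vinyl group ends cis to H10 and whose outside methyl becomes C20; C8 is set when enolate 20 is protonated, the methanol quench allowing equilibration to the equatorial methyl cis to C20. The step needs the [3,3] path to outrun alkoxide fragmentation and needs full transfer of alkene geometry, which the syn placement of the dienyl group from step 11, the small planar inside substituent, the rigid bicycle and the irreversible enolate formation should secure.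

Step 13
Reactants: 21 the cis-decalin vinyl ketone
Product: 22 (5,10-cis)-3,3-ethylenedioxy-13,14,15,16,18-pentanorcleroda-1,11-dien-7β-ol
Conditions: Li, NH3(l), THF, t-BuOH, −78 °C; NH4Cl
Reagents that add atoms: none
Why: Dissolving-metal reduction of the hindered ketone should give the thermodynamically preferred equatorial 7β-alcohol (trans to the C8 methyl), whereas hydride reagents would attack from the open β face, away from the axial C20 methyl and C4 methylene, and give the axial epimer; the isolated alkenes and the ketal are inert.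

Step 14
Reactants: 22 the 7β-alcohol
Product: 23 (5,10-cis)-3,3-ethylenedioxy-13,14,15,16,18-pentanorcleroda-1,11-dien-7β-yl acetate
Conditions: Ac2O, DMAP, pyridine, rt
Reagents that add atoms: acetic anhydride, CC(=O)OC(C)=O
Why: DMAP-catalysed acetylation of the secondary alcohol, with no change at any stereocentre.

Step 15
Reactants: 24 tert-butyl acetoacetate
Product: 25 tert-butyl (E)-3-[(trifluoromethylsulfonyl)oxy]but-2-enoate
Conditions: Tf2O, aq. Me4NOH, toluene, 5 °C
Reagents that add atoms: trifluoromethanesulfonic anhydride, O=S(=O)(OS(=O)(=O)C(F)(F)F)C(F)(F)F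
Why: Enol triflation of the β-keto ester under non-chelating conditions (tetramethylammonium enolate) should give the E-enol triflate, with triflate trans to the ester.

Step 16
Reactants: 23 the vinyl acetate; 25 tert-butyl (E)-3-[(trifluoromethylsulfonyl)oxy]but-2-enoate
Product: 27 tert-butyl 7β-acetoxy-3,3-ethylenedioxy-18-norcleroda-1,13E-dien-15-oate, via alkylborane 26 (not isolated)
Conditions: 9-BBN-H, THF, rt → 50 °C; then 25, PdCl2(dppf), AsPh3, Cs2CO3, DMF/H2O, rt
Reagents that add atoms: none
Why: Chemoselective anti-Markovnikov hydroboration of the monosubstituted alkene with 9-BBN, followed by B-alkyl Suzuki–Miyaura coupling in which oxidative addition of the enol triflate to zerovalent palladium and reductive elimination proceed with retention, should give the 13E trisubstituted enoate.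

Step 17
Reactants: 27 the ketal enoate
Product: 28 tert-butyl 7β-acetoxy-3-oxo-18-norcleroda-1,13E-dien-15-oate
Conditions: PPTS, acetone/H2O, 50 °C
Reagents that add atoms: water, O
Why: Mild acid-catalysed hydrolysis of the allylic dioxolane unmasks the 1-en-3-one while the tert-butyl ester and the acetate survive.

Step 18
Reactants: 28 the 1-en-3-one
Product: 29 tert-butyl 7β-acetoxy-1,2-epoxy-3-oxo-18-norclerod-13E-en-15-oate (cis-epoxide, either face of ring A)
Conditions: t-BuOOH, DBU, CH2Cl2, 0 °C → rt
Reagents that add atoms: tert-butyl hydroperoxide, CC(C)(C)OO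
Why: Weitz–Scheffer nucleophilic epoxidation (conjugate addition of the peroxide anion, then ring closure of the enolate) should pick the enone over the β,β-disubstituted enoate; the two new epoxide centres are removed again in step 20.

Step 19
Reactants: 29 the epoxy ketone
Product: 33 tert-butyl 7β-acetoxy-1,2-epoxy-3-oxocleroda-4(18),13E-dien-15-oate, via lithium enolate 30 (not isolated), via Mannich base 31 (not isolated), via ammonium iodide 32 (not isolated)
Conditions: LiN(SiMe3)2, THF, −78 °C; CH2=NMe2+ I−, −78 → 0 °C; MeI, CH2Cl2, rt; aq. NaHCO3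
Reagents that add atoms: Eschenmoser's salt (N,N-dimethylmethyleneiminium iodide), C=[N+](C)C.[I-]
Why: Kinetic deprotonation at C4, the only enolisable ketone position, with a hindered amide base, Mannich reaction of the enolate with Eschenmoser's salt, quaternisation and E1cB loss of trimethylamine (Eschenmoser methylenation) should give the α-methylene ketone, the less acidic acetate and enoate being expected to stay untouched at −78 °C.

Step 20
Reactants: 33 the α-methylene epoxy ketone
Product: 34 (5S,7S,8S,9R,10R)-7-acetoxy-2-hydroxy-3-oxocleroda-1,4(18),13E-trien-15-oic acid (CNP0192653.1)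
Conditions: TFA/H2O (9:1), CH2Cl2, 0 °C → rt
Reagents that add atoms: none
Why: Acid-promoted isomerisation of the α,β-epoxy ketone to the diosphenol (opening at C1 by water, then loss of water through the enediol) can give only the 2-hydroxy-1-en-3-one because C4 carries no hydrogen, and the same acid should cleave the tert-butyl ester by loss of isobutene while the acetate and all stereocentres remain.

**Compound list**

1 | 2-methoxy-3-methylphenol | COc1c(C)cccc1O | starting material
2 | benzyl vinyl ether | C=COCc1ccccc1 | starting material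
3 | 6,6-dimethoxy-5-methylcyclohexa-2,4-dien-1-one (quinone monoketal, formed in situ) | COC1(OC)C(C)=CC=CC1=O | intermediate
4 | rac-7-(benzyloxy)-3,3-dimethoxy-4-methylbicyclo[2.2.2]oct-5-en-2-one, benzyloxy syn to C5=C6 | COC1(OC)C(=O)[C@H]2C=C[C@]1(C)C[C@@H]2OCc1ccccc1 | intermediate
5 | rac-7-(benzyloxy)-4-methylbicyclo[2.2.2]oct-5-en-2-one | C1C(=O)[C@H]2C=C[C@]1(C)C[C@@H]2OCc1ccccc1 | intermediate
6 | rac-7-(benzyloxy)-4-methylspiro[bicyclo[2.2.2]oct-5-ene-2,2'-[1,3]dioxolane] | C1C2(OCCO2)[C@H]3C=C[C@]1(C)C[C@@H]3OCc1ccccc1 | intermediate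
7 | rac-4-methylspiro[bicyclo[2.2.2]oct-5-ene-2,2'-[1,3]dioxolan]-7-ol, hydroxyl syn to C5=C6 | C1C2(OCCO2)[C@H]3C=C[C@]1(C)C[C@@H]3O | intermediate
8 | (1S,4R,7S)-4-methylspiro[bicyclo[2.2.2]oct-5-ene-2,2'-[1,3]dioxolan]-7-yl (1S,4R)-4,7,7-trimethyl-3-oxo-2-oxabicyclo[2.2.1]heptane-1-carboxylate | C1C2(OCCO2)[C@H]3C=C[C@]1(C)C[C@@H]3OC(=O)[C@@]45CC[C@@](C)(C(=O)O4)C5(C)C | intermediate
9 | (1S,4R,7S)-4-methylspiro[bicyclo[2.2.2]oct-5-ene-2,2'-[1,3]dioxolan]-7-ol (single enantiomer) | C1C2(OCCO2)[C@H]3C=C[C@]1(C)C[C@@H]3O | intermediate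
10 | (1S,4R)-4-methylspiro[bicyclo[2.2.2]oct-5-ene-2,2'-[1,3]dioxolan]-7-one | C1C2(OCCO2)[C@H]3C=C[C@]1(C)CC3=O | intermediate
11 | but-2-yn-1-ol | CC#CCO | starting material
12 | 3,4-dimethyl-2,5-dihydro-1,2-oxamagnesole (oxamagnesacycle, formed in situ) | CC1=C(C)[Mg]OC1 | intermediate
13 | (Z)-3-iodo-2-methylbut-2-en-1-ol | OC/C(C)=C(/C)I | intermediate
14 | (Z)-3-iodo-2-methylbut-2-enal | O=C/C(C)=C(/C)I | intermediate
15 | (3Z)-4-iodo-3-methylpenta-1,3-diene | C=C/C(C)=C(/C)I | intermediate
16 | (3-methylpenta-2,4-dien-2-yl)lithium, lithium cis to the vinyl group (formed in situ) | C=C/C(C)=C(/C)[Li] | intermediate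
17 | dichloro(3-methylpenta-2,4-dien-2-yl)cerium, cerium cis to the vinyl group (formed in situ) | C=C/C(C)=C(/C)[Ce](Cl)Cl | intermediate
18 | (1S,4R,7R)-4-methyl-7-[(2Z)-3-methylpenta-2,4-dien-2-yl]spiro[bicyclo[2.2.2]oct-5-ene-2,2'-[1,3]dioxolan]-7-ol | C1C2(OCCO2)[C@H]3C=C[C@]1(C)C[C@]3(O)/C(C)=C(/C)C=C | intermediate
19 | potassium alkoxide of 18 (formed in situ) | C1C2(OCCO2)[C@H]3C=C[C@]1(C)C[C@]3([O-])/C(C)=C(/C)C=C.[K+] | intermediate
20 | potassium C7=C8 enolate of 21 (formed in situ) | C1C2(OCCO2)C=C[C@@H]3[C@@](C)(C=C)C(C)=C([O-])C[C@]13C.[K+] | intermediate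
21 | (5,10-cis)-3,3-ethylenedioxy-13,14,15,16,18-pentanorcleroda-1,11-dien-7-one; H10, C19, C9-vinyl β; C17, C20 α | C1C2(OCCO2)C=C[C@@H]3[C@@](C)(C=C)[C@H](C)C(=O)C[C@]13C | intermediate
22 | (5,10-cis)-3,3-ethylenedioxy-13,14,15,16,18-pentanorcleroda-1,11-dien-7β-ol | C1C2(OCCO2)C=C[C@@H]3[C@@](C)(C=C)[C@H](C)[C@@H](O)C[C@]13C | intermediate
23 | (5,10-cis)-3,3-ethylenedioxy-13,14,15,16,18-pentanorcleroda-1,11-dien-7β-yl acetate | C1C2(OCCO2)C=C[C@@H]3[C@@](C)(C=C)[C@H](C)[C@@H](OC(C)=O)C[C@]13C | intermediate
24 | tert-butyl acetoacetate | CC(=O)CC(=O)OC(C)(C)C | starting material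
25 | tert-butyl (E)-3-[(trifluoromethylsulfonyl)oxy]but-2-enoate | CC(C)(C)OC(=O)/C=C(\C)OS(=O)(=O)C(F)(F)F | intermediate
26 | C12 9-borabicyclo[3.3.1]nonan-9-yl derivative of 23 (formed in situ) | C1C2(OCCO2)C=C[C@@H]3[C@@](C)(CCB4C5CCCC4CCC5)[C@H](C)[C@@H](OC(C)=O)C[C@]13C | intermediate
27 | tert-butyl 7β-acetoxy-3,3-ethylenedioxy-18-norcleroda-1,13E-dien-15-oate | C1C2(OCCO2)C=C[C@@H]3[C@@](C)(CC/C(C)=C/C(=O)OC(C)(C)C)[C@H](C)[C@@H](OC(C)=O)C[C@]13C | intermediate
28 | tert-butyl 7β-acetoxy-3-oxo-18-norcleroda-1,13E-dien-15-oate | C1C(=O)C=C[C@@H]2[C@@](C)(CC/C(C)=C/C(=O)OC(C)(C)C)[C@H](C)[C@@H](OC(C)=O)C[C@]12C | intermediate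
29 | tert-butyl 7β-acetoxy-1,2-epoxy-3-oxo-18-norclerod-13E-en-15-oate (epoxide on either face) | C1C(=O)C2OC2[C@@H]3[C@@](C)(CC/C(C)=C/C(=O)OC(C)(C)C)[C@H](C)[C@@H](OC(C)=O)C[C@]13C | intermediate
30 | lithium C3=C4 enolate of 29 (formed in situ) | C1=C(O[Li])C2OC2[C@@H]3[C@@](C)(CC/C(C)=C/C(=O)OC(C)(C)C)[C@H](C)[C@@H](OC(C)=O)C[C@]13C | intermediate
31 | tert-butyl 7β-acetoxy-18-(dimethylamino)-1,2-epoxy-3-oxoclerod-13E-en-15-oate (Mannich base, formed in situ) | CN(C)CC1C(=O)C2OC2[C@@H]3[C@@](C)(CC/C(C)=C/C(=O)OC(C)(C)C)[C@H](C)[C@@H](OC(C)=O)C[C@]13C | intermediate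
32 | trimethylammonium iodide of 31 (formed in situ) | C[N+](C)(C)CC1C(=O)C2OC2[C@@H]3[C@@](C)(CC/C(C)=C/C(=O)OC(C)(C)C)[C@H](C)[C@@H](OC(C)=O)C[C@]13C.[I-] | intermediate
33 | tert-butyl 7β-acetoxy-1,2-epoxy-3-oxocleroda-4(18),13E-dien-15-oate | C=C1C(=O)C2OC2[C@@H]3[C@@](C)(CC/C(C)=C/C(=O)OC(C)(C)C)[C@H](C)[C@@H](OC(C)=O)C[C@]13C | intermediate
34 | (5S,7S,8S,9R,10R)-7-acetoxy-2-hydroxy-3-oxocleroda-1,4(18),13E-trien-15-oic acid | C=C1C(=O)C(O)=C[C@@H]2[C@@](C)(CC/C(C)=C/C(=O)O)[C@H](C)[C@@H](OC(C)=O)C[C@]12C | target

**Step count**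

Total: 20 steps. Longest linear sequence: 16 steps (1–7, 11–14, 16–20). Steps 8–10 and step 15 are side branches.

**Steps most likely to fail**

Step 12. The alkoxide may fragment by retro-addition, or the conjugated diene may oligomerise under KH, before the crowded boat transition state is reached (the inside vinyl group is pressed towards C5 and C10). The fallback runs the same disconnection as a neutral siloxy-Cope rearrangement. It sets out from 18, which is silylated (TMSOTf, 2,6-lutidine) to the trimethylsilyl ether of 18 F1. This is heated in degassed o-dichlorobenzene at about 200 °C in base-washed glass to give the C7=C8 trimethylsilyl enol ether of 21 F2. Methanolysis (K2CO3, MeOH), which also equilibrates C8, comes back to the route at 21.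

Step 20. Under the acid needed, the enediol formed on the way to the diosphenol may protonate at C18 and pull the exocyclic double bond into the ring, water may add to the α-methylene ketone, or epoxide opening may stall. The fallback makes the diosphenol before the methylene group is present and sets out from 29. H2SO4 (cat.) in AcOH should isomerise the epoxy ketone and cleave the tert-butyl ester to give 7β-acetoxy-2-hydroxy-3-oxo-18-norcleroda-1,13E-dien-15-oic acid F4. MOMCl and i-Pr2NEt protect both acidic groups as the bis(methoxymethyl) derivative F5; if the other enol tautomer is also trapped, the isomers are separated here. LiN(SiMe3)2 at −78 °C gives the lithium C3=C4 enolate of F5 F6, Eschenmoser's salt the Mannich base F7, MeI its methiodide F8, and aqueous NaHCO3 the 4(18)-methylene bis(methoxymethyl) compound F9. TFA in CH2Cl2 at 0 °C removes both methoxymethyl groups and comes back to the route at 34.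

Step 19. The amide base may deprotonate the acetate or the γ-position of the enoate instead of C4, or attack the epoxide. The fallback avoids strong base and sets out from 29. Soft enolisation (TMSOTf, Et3N, CH2Cl2, 0 °C) can occur only towards C4 and gives the C3=C4 trimethylsilyl enol ether of 29 F3. This reacts with Eschenmoser's salt in CH2Cl2 (Mannich reaction of a silyl enol ether) and comes back to the route at 31, which is quaternised and eliminated as before.

**Further compounds**

F1 | step 12 | trimethylsilyl ether of 18 | C1C2(OCCO2)[C@H]3C=C[C@]1(C)C[C@]3(O[Si](C)(C)C)/C(C)=C(/C)C=C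
F2 | step 12 | C7=C8 trimethylsilyl enol ether of 21 | C1C2(OCCO2)C=C[C@@H]3[C@@](C)(C=C)C(C)=C(O[Si](C)(C)C)C[C@]13C
F3 | step 19 | C3=C4 trimethylsilyl enol ether of 29 | C1=C(O[Si](C)(C)C)C2OC2[C@@H]3[C@@](C)(CC/C(C)=C/C(=O)OC(C)(C)C)[C@H](C)[C@@H](OC(C)=O)C[C@]13C
F4 | step 20 | 7β-acetoxy-2-hydroxy-3-oxo-18-norcleroda-1,13E-dien-15-oic acid | C1C(=O)C(O)=C[C@@H]2[C@@](C)(CC/C(C)=C/C(=O)O)[C@H](C)[C@@H](OC(C)=O)C[C@]12C
F5 | step 20 | methoxymethyl 7β-acetoxy-2-(methoxymethoxy)-3-oxo-18-norcleroda-1,13E-dien-15-oate | C1C(=O)C(OCOC)=C[C@@H]2[C@@](C)(CC/C(C)=C/C(=O)OCOC)[C@H](C)[C@@H](OC(C)=O)C[C@]12C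
F6 | step 20 | lithium C3=C4 enolate of F5 | C1=C(O[Li])C(OCOC)=C[C@@H]2[C@@](C)(CC/C(C)=C/C(=O)OCOC)[C@H](C)[C@@H](OC(C)=O)C[C@]12C
F7 | step 20 | 18-(dimethylamino) Mannich base of F5 | CN(C)CC1C(=O)C(OCOC)=C[C@@H]2[C@@](C)(CC/C(C)=C/C(=O)OCOC)[C@H](C)[C@@H](OC(C)=O)C[C@]12C
F8 | step 20 | methiodide of F7 | C[N+](C)(C)CC1C(=O)C(OCOC)=C[C@@H]2[C@@](C)(CC/C(C)=C/C(=O)OCOC)[C@H](C)[C@@H](OC(C)=O)C[C@]12C.[I-]
F9 | step 20 | methoxymethyl 7β-acetoxy-2-(methoxymethoxy)-3-oxocleroda-1,4(18),13E-trien-15-oate | C=C1C(=O)C(OCOC)=C[C@@H]2[C@@](C)(CC/C(C)=C/C(=O)OCOC)[C@H](C)[C@@H](OC(C)=O)C[C@]12C
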